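**Plan**

- Retrosynthesis: (i) the spiro-epoxide oxygen is removed to leave C=CH2 on the one-carbon bridge; (ii) lactone ring A (its O–C(CH3)2 and C(=O)–O bonds) and the ring B diene go back to a ring B enol ether/ketone; (iii) the bicyclo[3.3.1]nonane is cut at three C–C bonds: ring-fusion CH–CH2, methyl-bearing bridgehead–bridging carbon (closes ring C), ester-bearing bridgehead–CH2 (closes ring D); (iv) quaternary ring B carbon–CH3.
- Forward: ring B comes first (from cycloheptane-1,3-dione; its quaternary carbon by asymmetric conjugate addition; a propargylic carbonate is carbonylated to a buta-2,3-dienoate). Rings C and D are then built in one flask with 2,4-dimethylpenta-1,4-dien-3-one, followed by methyl addition/transposition, ring A by carbonylation and Grignard lactonization, and the epoxide last.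
- Enabling feature: the bridging carbon lies between the ester-bearing bridgehead and its exocyclic CH2, so it is the central carbon of a 2-substituted allenoate. The chain CH2–C(CH3)–C(=O)–C(CH3)–CH2 that links the ring-fusion CH, the ketone and the ester bridgehead is a symmetrical diisopropenyl ketone.
- Stereochemistry: the quaternary ring B carbon comes from ligand-controlled conjugate addition; the ring-fusion CH from anti addition next to it; both bridgeheads from the trans B/C fusion and the bicyclic constraint; the carbinol from exo-face enolate oxidation; the epoxide from delivery by the tertiary hydroxyl group.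

Key step: step 12

Remark: rings are called A (lactone), B (seven-membered), C (six-membered ring fused to B) and D (six-membered ring with ketone and carbinol); the ligand antipode in step 6 is the one that gives the (S) quaternary carbon; ketone 17 is made in one step because its commercial supply is uncertain.

**Route**

Step 1
Reactants: 1 cycloheptane-1,3-dione; 2 tert-butyl bromoacetate
Product: 3 tert-butyl 2-(2,7-dioxocycloheptyl)acetate
Conditions: K2CO3, acetone, 56 °C
Reagents that add atoms: none
Why: C-alkylation of the 1,3-diketone enolate by the reactive alpha-bromo ester (enolate alkylation) should place the future lactone CH2C(=O) arm on the ring B carbon between the two carbonyl groups.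

Step 2
Reactants: 3 tert-butyl 2-(2,7-dioxocycloheptyl)acetate
Product: 4 tert-butyl 2-(2-methoxy-7-oxocyclohept-1-en-1-yl)acetate
Conditions: Me2SO4, K2CO3, acetone, 23 °C
Reagents that add atoms: dimethyl sulfate, COS(=O)(=O)OC
Why: O-methylation of the symmetrical 2-substituted 1,3-dione (vinylogous ester formation) should give a single enol ether, which keeps one carbonyl for enolate chemistry and stores the other for the later transposition.

Step 3
Reactants: 4 tert-butyl 2-(2-methoxy-7-oxocyclohept-1-en-1-yl)acetate
Product: 5 tert-butyl 2-(2-methoxy-7-oxocyclohepta-1,5-dien-1-yl)acetate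
Conditions: lithium diisopropylamide (1.05 equiv), THF, −78 °C; N-tert-butylbenzenesulfinimidoyl chloride, −78 °C
Reagents that add atoms: none
Why: kinetic alpha-prime enolization of the vinylogous ester (expected to be faster than enolization of the hindered tert-butyl ester) followed by one-pot sulfinimidoyl chloride dehydrogenation of the lithium enolate should give the cross-conjugated dienone.

Step 4
Reactants: 5 tert-butyl 2-(2-methoxy-7-oxocyclohepta-1,5-dien-1-yl)acetate; 6 tert-butyldimethyl(prop-2-yn-1-yloxy)silane
Product: 8 racemic alkynyl silyl dienol ether, via zinc acetylide 7 (not isolated)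
Conditions: 6, n-BuLi, THF, −78 °C; ZnBr2, 0 °C; then 5, TBSOTf, THF/Et2O, −40 °C
Reagents that add atoms: tert-butyldimethylsilyl trifluoromethanesulfonate, CC(C)(C)[Si](C)(C)OS(=O)(=O)C(F)(F)F
Why: silyl triflate-promoted conjugate addition of an alkynylzinc halide to a cyclic enone should occur at the unsubstituted beta-prime CH and not at the donor-deactivated methoxy-bearing beta carbon, and the enolate is trapped as its silyl ether.

Step 5
Reactants: 8 racemic alkynyl silyl dienol ether
Product: 9 tert-butyl 2-[5-[3-(tert-butyldimethylsilyloxy)prop-1-yn-1-yl]-2-methoxy-7-oxocyclohepta-1,5-dien-1-yl]acetate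
Conditions: Pd(OAc)2 (1.1 equiv), MeCN, 23 °C
Reagents that add atoms: none
Why: Saegusa–Ito oxidation of the silyl dienol ether should restore the enone, which now carries the alkynyl group on its beta carbon.

Step 6
Reactants: 9 beta-alkynyl dienone
Product: 10 (5S)-5-methyl ketone with the quaternary ring B carbon
Conditions: Me3Al (1.5 equiv), copper thiophene-2-carboxylate (5 mol %), binaphthol-derived N,N-bis(1-phenylethyl)phosphoramidite (10 mol %, all-like diastereomer, of the enantiomeric series that gives the (5S) ketone), Et2O, −30 °C; aq. potassium sodium tartrate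
Reagents that add atoms: trimethylaluminium, C[Al](C)C
Why: copper-catalysed asymmetric conjugate addition of Me3Al to a beta-substituted cyclic enone, a reaction type that is 1,4-selective on beta-alkynyl enones, should create the quaternary methyl-bearing ring B carbon with its configuration set by the chiral ligand.

Step 7
Reactants: 10 (5S)-5-methyl ketone
Product: 11 propargylic alcohol
Conditions: Bu4NF, AcOH, THF, 0 °C
Reagents that add atoms: none
Why: buffered fluoride should cleave the primary silyl ether (silyl ether deprotection) without touching the enol ether or the tert-butyl ester.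

Step 8
Reactants: 11 propargylic alcohol
Product: 12 propargylic methyl carbonate
Conditions: ClCO2Me, pyridine, CH2Cl2, 0 °C
Reagents that add atoms: methyl chloroformate, COC(=O)Cl
Why: acylation of the primary alcohol installs the carbonate leaving group needed for the carbonylation.

Step 9
Reactants: 12 propargylic methyl carbonate
Product: 13 silyl dienol ether of 12
Conditions: lithium diisopropylamide (1.1 equiv), THF, −78 °C; TBSOTf, −78 °C
Reagents that add atoms: tert-butyldimethylsilyl trifluoromethanesulfonate, CC(C)(C)[Si](C)(C)OS(=O)(=O)C(F)(F)F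
Why: kinetic alpha-prime deprotonation of the vinylogous ester and O-silylation should give the cross-conjugated silyl dienol ether regiospecifically at the CH2 next to the quaternary carbon, which stores the enolate needed for the key step.

Step 10
Reactants: 13 silyl dienol ether of 12
Product: 14 buta-2,3-dienoate (allenoate) silyl dienol ether
Conditions: CO (1 atm), Pd(OAc)2 (5 mol %), PPh3 (20 mol %), MeOH, 40 °C
Reagents that add atoms: carbon monoxide, [C-]#[O+]
Why: palladium-catalysed carbonylation of a propargylic carbonate (SN2′ ionization to an allenylpalladium methoxide, CO insertion, ester formation with the methoxide released from the carbonate) should give the 2-substituted buta-2,3-dienoate with the ester on the carbon attached to the quaternary center, while the silyl dienol ether survives the neutral medium.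

Step 11
Reactants: 15 methacryloyl chloride; 16 isopropenylmagnesium bromide
Product: 17 2,4-dimethylpenta-1,4-dien-3-one
Conditions: Fe(acac)3 (3 mol %), THF, −78 °C
Reagents that add atoms: none
Why: iron-catalysed acylation of the Grignard reagent by the acid chloride should stop at the ketone and give the symmetrical diisopropenyl ketone.

Step 12
Reactants: 14 buta-2,3-dienoate silyl dienol ether; 17 2,4-dimethylpenta-1,4-dien-3-one
Product: 21 tetracyclic hydroxy diketone (rings B, C and D), via Michael adduct enolate 18 (not isolated), via ring C dienolate 19 (not isolated), via bicyclic enolate 20 (not isolated)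
Conditions: 17 (3 equiv), tris(dimethylamino)sulfonium difluorotrimethylsilicate (1.05 equiv, slow addition), THF, −78 → −20 °C; then 2-(phenylsulfonyl)-3-phenyloxaziridine, −78 °C; AcOH
Reagents that add atoms: 2-(phenylsulfonyl)-3-phenyloxaziridine, O=S(=O)(c1ccccc1)N1OC1c1ccccc1
Why: Proposed new method: fluoride removes the silyl group of 14 to free the ring B enolate, which adds to one isopropenyl group of 17 (18); the new ketone enolate then attacks the central carbon of the buta-2,3-dienoate, closing ring C and forming the bond between the methyl-bearing bridgehead and the bridging carbon (19), the resulting ester dienolate adds through its alpha carbon to the second isopropenyl group, closing ring D (20), and the last enolate is hydroxylated in the same flask. The closest known reaction types are the intramolecular double Michael reaction of enolates that builds bridged bicycles, the conjugate addition of ketone enolates to the central carbon of allenoates, and the double Michael annulation of divinyl ketones; their combination in one three-component operation is the new element. Ring C closes in the 6-endo mode on the allenoate and ring D in the 6-endo-trig mode on the enone, both through chair-like six-membered arrays. The ring-fusion CH is set by approach of 17 anti to the larger (allenoate) substituent of the neighbouring quaternary carbon; the two bridgeheads follow from the trans B/C fusion and from the need for the acyl group to be axial in order to bridge (the epimeric adduct cannot close ring D and can return by retro-Michael reaction); the carbinol carbon is set by attack of the oxaziridine on the exo face of enolate 20, away from ring C. The step needs carbon attack and the right order of additions: the first enolate cannot reach the allenoate carbon through a four-membered ring and its oxygen addition is reversible, while each later enolate finds its acceptor within a six-membered array, so excess 17 and low temperature should suffice.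

Step 13
Reactants: 21 tetracyclic hydroxy diketone
Product: 23 ring B enone with the ring B methyl group, via carbinol 22 (not isolated)
Conditions: CeCl3, MeLi (3 equiv), THF, −78 °C; then 1 M HCl, THF, 0 °C
Reagents that add atoms: methyllithium, [Li]C
Why: 1,2-addition of the methylcerium reagent to the vinylogous ester carbonyl (the ring D ketone lies between two fully substituted carbons, the bridgehead ester is neopentyl and the other ester is tert-butyl), then acid hydrolysis and dehydration (Stork–Danheiser transposition), should give the tetrasubstituted enone.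

Step 14
Reactants: 23 ring B enone
Product: 24 dienyl triflate
Conditions: lithium diisopropylamide (2.2 equiv, the first equivalent for the OH), THF, −78 °C; PhNTf2, −78 → 0 °C
Reagents that add atoms: N-phenylbis(trifluoromethanesulfonimide), O=S(=O)(N(c1ccccc1)S(=O)(=O)C(F)(F)F)C(F)(F)F
Why: kinetic alpha-prime deprotonation of the enone at its only CH2 next to the carbonyl and O-triflation (enol triflate formation) should give the 2-triflyloxy-1,3-diene of ring B regiospecifically, since the ring D ketone has no alpha hydrogen.

Step 15
Reactants: 24 dienyl triflate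
Product: 25 methyl dienoate
Conditions: CO (1 atm), Pd(OAc)2 (10 mol %), 1,3-bis(diphenylphosphino)propane (10 mol %), Et3N, MeOH/DMF, 60 °C
Reagents that add atoms: carbon monoxide, [C-]#[O+]; methanol, CO
Why: palladium-catalysed methoxycarbonylation of the alkenyl triflate should put the carboxyl carbon of the future C(CH3)2–O unit on the diene.

Step 16
Reactants: 25 methyl dienoate
Product: 27 lactone with exocyclic methylene (de-epoxy target), via tertiary alkoxide 26 (not isolated)
Conditions: MeMgBr (5 equiv), THF, −20 °C; acetone (destroys excess reagent); then 45 °C; aq. NH4Cl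
Reagents that add atoms: methylmagnesium bromide, C[Mg]Br
Why: double Grignard addition to the least hindered ester (the dienoate) gives the dimethylcarbinol alkoxide, which on warming should close onto the tert-butyl ester (lactonization), so that ring A and its base-sensitive beta,gamma-unsaturated lactone appear only after the last strong-base step.

Step 17
Reactants: 27 lactone with exocyclic methylene
Product: 28 target spiro-epoxide
Conditions: VO(acac)2 (10 mol %), t-BuOOH (1.5 equiv), CH2Cl2, 0 → 23 °C
Reagents that add atoms: tert-butyl hydroperoxide, CC(C)(C)OO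
Why: vanadium-catalysed hydroxyl-directed epoxidation: the tertiary alcohol of ring D, which points at the one-carbon bridge in the boat form of ring D, should deliver oxygen to the ring D face of the exocyclic methylene (also the face not shielded by the axial angular methyl group), leaving the undirected ring B diene untouched and placing the epoxide oxygen syn to the carbinol bridge as in the target.

**Compound list**

1 | cycloheptane-1,3-dione | O=C1CCCCC(=O)C1 | starting material
2 | tert-butyl bromoacetate | BrCC(=O)OC(C)(C)C | starting material
3 | tert-butyl 2-(2,7-dioxocycloheptyl)acetate | O=C1CCCCC(=O)C1CC(=O)OC(C)(C)C | intermediate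
4 | tert-butyl 2-(2-methoxy-7-oxocyclohept-1-en-1-yl)acetate | COC1=C(CC(=O)OC(C)(C)C)C(=O)CCCC1 | intermediate
5 | tert-butyl 2-(2-methoxy-7-oxocyclohepta-1,5-dien-1-yl)acetate | COC1=C(CC(=O)OC(C)(C)C)C(=O)C=CCC1 | intermediate
6 | tert-butyldimethyl(prop-2-yn-1-yloxy)silane | C#CCO[Si](C)(C)C(C)(C)C | starting material
7 | bromo[3-(tert-butyldimethylsilyloxy)prop-1-yn-1-yl]zinc | Br[Zn]C#CCO[Si](C)(C)C(C)(C)C | intermediate
8 | tert-butyl 2-[7-(tert-butyldimethylsilyloxy)-5-[3-(tert-butyldimethylsilyloxy)prop-1-yn-1-yl]-2-methoxycyclohepta-1,6-dien-1-yl]acetate (racemic) | COC1=C(CC(=O)OC(C)(C)C)C(O[Si](C)(C)C(C)(C)C)=CC(C#CCO[Si](C)(C)C(C)(C)C)CC1 | intermediate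
9 | tert-butyl 2-[5-[3-(tert-butyldimethylsilyloxy)prop-1-yn-1-yl]-2-methoxy-7-oxocyclohepta-1,5-dien-1-yl]acetate | COC1=C(CC(=O)OC(C)(C)C)C(=O)C=C(C#CCO[Si](C)(C)C(C)(C)C)CC1 | intermediate
10 | tert-butyl 2-[(5S)-5-[3-(tert-butyldimethylsilyloxy)prop-1-yn-1-yl]-2-methoxy-5-methyl-7-oxocyclohept-1-en-1-yl]acetate | O=C1C[C@@](C)(C#CCO[Si](C)(C)C(C)(C)C)CCC(OC)=C1CC(=O)OC(C)(C)C | intermediate
11 | tert-butyl 2-[(5S)-5-(3-hydroxyprop-1-yn-1-yl)-2-methoxy-5-methyl-7-oxocyclohept-1-en-1-yl]acetate | O=C1C[C@@](C)(C#CCO)CCC(OC)=C1CC(=O)OC(C)(C)C | intermediate
12 | tert-butyl 2-[(5S)-2-methoxy-5-[3-(methoxycarbonyloxy)prop-1-yn-1-yl]-5-methyl-7-oxocyclohept-1-en-1-yl]acetate | O=C1C[C@@](C)(C#CCOC(=O)OC)CCC(OC)=C1CC(=O)OC(C)(C)C | intermediate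
13 | tert-butyl 2-[(5S)-7-(tert-butyldimethylsilyloxy)-2-methoxy-5-[3-(methoxycarbonyloxy)prop-1-yn-1-yl]-5-methylcyclohepta-1,6-dien-1-yl]acetate | COC1=C(CC(=O)OC(C)(C)C)C(O[Si](C)(C)C(C)(C)C)=C[C@@](C)(C#CCOC(=O)OC)CC1 | intermediate
14 | methyl 2-[(1S)-4-(2-tert-butoxy-2-oxoethyl)-3-(tert-butyldimethylsilyloxy)-5-methoxy-1-methylcyclohepta-2,4-dien-1-yl]buta-2,3-dienoate | COC1=C(CC(=O)OC(C)(C)C)C(O[Si](C)(C)C(C)(C)C)=C[C@@](C)(C(=C=C)C(=O)OC)CC1 | intermediate
15 | methacryloyl chloride | C=C(C)C(Cl)=O | starting material
16 | isopropenylmagnesium bromide | C=C(C)[Mg]Br | starting material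
17 | 2,4-dimethylpenta-1,4-dien-3-one | C=C(C)C(=O)C(C)=C | intermediate
18 | enolate of the first Michael adduct: ring B ketone of 14 whose alpha CH carries, trans to the allenoate on the neighbouring quaternary carbon, the chain CH2–C(CH3)=C(O−)–C(CH3)=CH2 | COC1=C(CC(=O)OC(C)(C)C)C(=O)[C@H](CC(C)=C([O-])C(C)=C)[C@@](C)(C(=C=C)C(=O)OC)CC1 | intermediate
19 | ester dienolate with ring C closed trans to ring B: new quaternary carbon bears CH3 (equatorial) and methacryloyl (axial); exocyclic CH2 on the carbon between it and the enolate carbon | COC([O-])=C1C(=C)[C@](C)(C(=O)C(C)=C)C[C@H]2C(=O)C(CC(=O)OC(C)(C)C)=C(OC)CC[C@]12C | intermediate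
20 | ketone enolate with ring D closed: bicyclo[3.3.1]nonane with CO2CH3 and CH3 bridgeheads, C=CH2 one-carbon bridge and CH2–C(CH3)=C(O−) bridge, trans-fused to ring B | COC(=O)[C@]12CC(C)=C([O-])[C@](C)(C[C@H]3C(=O)C(CC(=O)OC(C)(C)C)=C(OC)CC[C@@]31C)C2=C | intermediate
21 | tetracyclic hydroxy diketone: ring B = 2-(tert-butoxycarbonylmethyl)-3-methoxycyclohept-2-en-1-one trans-fused at C7 (H) and C6 (angular CH3) to ring C; rings C and D = bicyclo[3.3.1]nonane with CO2CH3 on the bridgehead next to the angular-methyl carbon, CH3 on the other bridgehead, C=CH2 as one-carbon bridge and CH2–C(CH3)(OH)–C(=O) as second three-carbon bridge (OH exo, its CH3 toward ring C) | COC(=O)[C@]12C[C@@](C)(O)C(=O)[C@](C)(C[C@H]3C(=O)C(CC(=O)OC(C)(C)C)=C(OC)CC[C@@]31C)C2=C | intermediate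
22 | tertiary carbinol from methyl addition to the ring B carbonyl of 21 (formed as its metal alkoxide, either epimer at the new carbinol carbon) | COC(=O)[C@]12C[C@@](C)(O)C(=O)[C@](C)(C[C@H]3C(C)(O)C(CC(=O)OC(C)(C)C)=C(OC)CC[C@@]31C)C2=C | intermediate
23 | transposed enone: as 21 but ring B = 2-(tert-butoxycarbonylmethyl)-3-methylcyclohept-2-en-1-one fused at C4 (H) and C5 (angular CH3) | COC(=O)[C@]12C[C@@](C)(O)C(=O)[C@](C)(C[C@H]3C(C)=C(CC(=O)OC(C)(C)C)C(=O)CC[C@@]31C)C2=C | intermediate
24 | dienyl triflate: enol triflate of the ring B ketone of 23 toward its CH2 (ring B 1,3-diene, OTf on the inner diene carbon next to CH=) | COC(=O)[C@]12C[C@@](C)(O)C(=O)[C@](C)(C[C@H]3C(C)=C(CC(=O)OC(C)(C)C)C(OS(=O)(=O)C(F)(F)F)=CC[C@@]31C)C2=C | intermediate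
25 | methyl dienoate: as 24 with CO2CH3 in place of OTf | COC(=O)[C@]12C[C@@](C)(O)C(=O)[C@](C)(C[C@H]3C(C)=C(CC(=O)OC(C)(C)C)C(C(=O)OC)=CC[C@@]31C)C2=C | intermediate
26 | bromomagnesium alkoxide of the dimethylcarbinol: as 25 with C(CH3)2O− in place of CO2CH3 | COC(=O)[C@]12C[C@@](C)(O)C(=O)[C@](C)(C[C@H]3C(C)=C(CC(=O)OC(C)(C)C)C(C(C)(C)[O-])=CC[C@@]31C)C2=C | intermediate
27 | de-epoxy target: lactone ring A closed (O–C(CH3)2 on the diene, CH2–C(=O) on the methyl-bearing alkene), one-carbon bridge C=CH2, all five stereocentres as in the target | COC(=O)[C@]12C[C@@](C)(O)C(=O)[C@](C)(C[C@H]3C(C)=C4CC(=O)OC(C)(C)C4=CC[C@@]31C)C2=C | intermediate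
28 | target: spiro-epoxide on the one-carbon bridge with oxygen syn to the ketone/carbinol bridge (ring D) and CH2 syn to ring C; ring-fusion H and angular CH3 trans; tertiary OH exo | COC(=O)[C@]12C[C@@](C)(O)C(=O)[C@](C)(C[C@H]3C(C)=C4CC(=O)OC(C)(C)C4=CC[C@@]31C)[C@]21CO1 | target

**Count and risks**

Total step count: 17. Longest linear sequence: 16 steps (steps 1–10 and 12–17); step 11 makes the second fragment.

The three steps most likely to fail:

1. Step 12 (proposed new method). The freed ring B enolate may add through oxygen to its own allenoate or to a second molecule, or be quenched by proton transfer from the tert-butyl ester CH2, before it meets 17; the ring C closure may also give the epimer that cannot bridge. Fallback with known reactions, with the union moved in front of the allenoate: from 13, TBSOTf-catalysed Mukaiyama–Michael addition to 17 should give silyl enol ether adduct F1 while the propargylic carbonate stays inert. Palladium-catalysed carbonylation as in step 10 then gives allenoate F2. Tris(dimethylamino)sulfonium difluorotrimethylsilicate followed by the oxaziridine then brings about the intramolecular double Michael reaction and the hydroxylation, and the sequence comes back at 21.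

2. Step 13. The methyl nucleophile may also attack the ring D ketone or an ester, and the carbinol may not transpose cleanly. Fallback with the ketone masked and the hydroxyl group introduced later: from 14 (with 17), step 12 is run with a TBSOTf quench of enolate 20 in place of the oxaziridine, which should give ring D silyl enol ether F3. MeLi/CeCl3 followed by pyridinium p-toluenesulfonate in wet acetone gives enone F4. Rubottom oxidation with dimethyldioxirane gives silyloxy ketone F5, and HF·pyridine brings the sequence back at 23.

3. Step 17. Oxygen transfer to the electron-rich ring B diene may compete if the hydroxyl group directs poorly. Fallback with the epoxide made before the diene exists: from 23, whose only electron-rich alkene is the exocyclic methylene, m-chloroperbenzoic acid with NaHCO3 should give epoxy enone F6. The conditions of steps 14 and 15 then give epoxy triflate F7 and epoxy dienoate F8, and the Grignard addition and lactonization of step 16, through epoxy alkoxide F9, end directly at 28.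

**Further compounds**

F1 | step 12 | Mukaiyama–Michael adduct of 13 and 17: ring B ketone with the silyl enol ether chain CH2–C(CH3)=C(OTBS)–C(CH3)=CH2 trans to the propargylic carbonate arm | COC1=C(CC(=O)OC(C)(C)C)C(=O)[C@H](CC(C)=C(O[Si](C)(C)C(C)(C)C)C(C)=C)[C@@](C)(C#CCOC(=O)OC)CC1
F2 | step 12 | buta-2,3-dienoate from F1 | COC1=C(CC(=O)OC(C)(C)C)C(=O)[C@H](CC(C)=C(O[Si](C)(C)C(C)(C)C)C(C)=C)[C@@](C)(C(=C=C)C(=O)OC)CC1
F3 | step 13 | tert-butyldimethylsilyl enol ether of the ring D ketone (O-silylated 20) | COC(=O)[C@]12CC(C)=C(O[Si](C)(C)C(C)(C)C)[C@](C)(C[C@H]3C(=O)C(CC(=O)OC(C)(C)C)=C(OC)CC[C@@]31C)C2=C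
F4 | step 13 | transposed ring B enone with the ring D silyl enol ether intact | COC(=O)[C@]12CC(C)=C(O[Si](C)(C)C(C)(C)C)[C@](C)(C[C@H]3C(C)=C(CC(=O)OC(C)(C)C)C(=O)CC[C@@]31C)C2=C
F5 | step 13 | tert-butyldimethylsilyl ether of 23 at the tertiary carbinol | COC(=O)[C@]12C[C@@](C)(O[Si](C)(C)C(C)(C)C)C(=O)[C@](C)(C[C@H]3C(C)=C(CC(=O)OC(C)(C)C)C(=O)CC[C@@]31C)C2=C
F6 | step 17 | spiro-epoxide of enone 23 | COC(=O)[C@]12C[C@@](C)(O)C(=O)[C@](C)(C[C@H]3C(C)=C(CC(=O)OC(C)(C)C)C(=O)CC[C@@]31C)[C@]21CO1
F7 | step 17 | spiro-epoxide of dienyl triflate 24 | COC(=O)[C@]12C[C@@](C)(O)C(=O)[C@](C)(C[C@H]3C(C)=C(CC(=O)OC(C)(C)C)C(OS(=O)(=O)C(F)(F)F)=CC[C@@]31C)[C@]21CO1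
F8 | step 17 | spiro-epoxide of methyl dienoate 25 | COC(=O)[C@]12C[C@@](C)(O)C(=O)[C@](C)(C[C@H]3C(C)=C(CC(=O)OC(C)(C)C)C(C(=O)OC)=CC[C@@]31C)[C@]21CO1
F9 | step 17 | spiro-epoxide of alkoxide 26 | COC(=O)[C@]12C[C@@](C)(O)C(=O)[C@](C)(C[C@H]3C(C)=C(CC(=O)OC(C)(C)C)C(C(C)(C)[O-])=CC[C@@]31C)[C@]21CO1
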